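**Retrosynthetic overview** (ring carbons numbered as in quinic acid; C-1 carries the carboxyl carbon C-7)
1. Target 16 ⇐ one acid hydrolysis (four aryl acetates, one silyl ether, one γ-lactone) of bis-ester 15 ⇐ double acylation of 4-O-silyl quinide 11, whose only free hydroxyls are O-1 and O-3, with acid chloride 14.
2. 11 ⇐ hydrogenolysis, lactonisation (temporary C-7/O-5 γ-lactone) and hydroxyl-directed reduction of the 5-oxocyclohexane 8.
3. 8 ⇐ cut the ring bonds C-3–C-4 and C-1–C-6: 1-oxadiene 3 (C-7, C-1, C-2, C-3) plus enediol bis-silyl ether 5 (C-4, C-5, C-6), joined in one flask by a hetero-Diels–Alder reaction to a temporary dihydropyran (its O–C-5 bond is not in the target) and an acid-triggered ring switch (aldol) to the carbocycle.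
4. Enabling feature: C-1 and C-3 both carry oxygen and are separated only by the methylene C-2, so O=C-1–C-2=C-3–O is a latent 4-alkoxy-2-oxobut-3-enoate; the oxygenated C-5 lies between C-4 and C-6, so as a ketone it makes both neighbours nucleophilic; O-1/O-3 are cis-1,3 and C-7/O-5 are cis, which the ring closure and the lactone exploit.
5. Ring order: dihydropyran (temporary), cyclohexane, γ-lactone (temporary, opened in the last step).

Key step: step 3

Assumption: the facial sense of the divalent-copper catalyst (t-Bu-box = 2,2′-(propane-2,2-diyl)bis(4-tert-butyl-4,5-dihydrooxazole)) is taken from the square-planar chelate model for 2-oxo esters, in which the (S,S)-ligand leaves the Si face of the ketone carbon and the same side of the conjugated terminus open; on that model the (R,R)-ligand is needed in step 3, and both antipodes are commercial.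

**Step 1**
Reactants: 1 benzyl vinyl ether; 2 methyl chlorooxoacetate
Product: 3 methyl (3E)-4-(benzyloxy)-2-oxobut-3-enoate
Conditions: pyridine, CH2Cl2, 0 °C → rt
Reagents that add atoms: none
Why: C-acylation of the electron-rich enol ether by the oxalyl chloride followed by pyridine-mediated loss of HCl (acylation of vinyl ethers, the usual entry to 4-alkoxy-2-oxobut-3-enoates) should give the more stable E-alkene, and no stereocenter is formed.

**Step 2**
Reactants: 4 1-[(tert-butyldimethylsilyl)oxy]propan-2-one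
Product: 5 tert-butyl(dimethyl){[(1Z)-2-[(trimethylsilyl)oxy]prop-1-en-1-yl]oxy}silane
Conditions: Me3SiOTf, Et3N, CH2Cl2, 0 °C → rt
Reagents that add atoms: trimethylsilyl trifluoromethanesulfonate, C[Si](C)(C)OS(=O)(=O)C(F)(F)F
Why: soft enolisation and O-silylation (silyl enol ether formation) toward the more acidic oxygen-bearing methylene should give the 1,2-bis(silyloxy)alkene, the Z isomer being expected to predominate and the geometry being uncritical because C-4 later sits next to a ketone.

**Step 3**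
Reactants: 3 methyl (3E)-4-(benzyloxy)-2-oxobut-3-enoate; 5 tert-butyl(dimethyl){[(1Z)-2-[(trimethylsilyl)oxy]prop-1-en-1-yl]oxy}silane
Product: 8 methyl (1S,3R,4R)-3-(benzyloxy)-4-[(tert-butyldimethylsilyl)oxy]-1-hydroxy-5-oxocyclohexane-1-carboxylate, via dihydropyran cycloadduct 6 (not isolated), via open-chain diketone 7 (not isolated)
Conditions: [Cu((R,R)-t-Bu-box)](OTf)2 (10 mol%), THF, −78 → −40 °C; then CF3CO2H (1 equiv), H2O (5 equiv), 0 °C → rt
Reagents that add atoms: none
Why: Proposed new method: the bis(oxazoline) complex of divalent copper chelates the 2-oxo ester of 3 and catalyses an inverse-electron-demand hetero-Diels–Alder reaction with 5 (closest known reaction type: enantioselective cycloadditions of 4-alkoxy-2-oxobut-3-enoates with enol ethers), which forms the C-3–C-4 bond together with a temporary O–C-5 bond in dihydropyran 6; aqueous acid then cleaves the labile silyl ketal of 6 to the 1,5-dicarbonyl compound 7, whose methyl-ketone enol adds to the 2-oxo ester to forge the C-6–C-1 bond (closest known reaction types: Ferrier carbocyclisation of enol pyranoses, amine-mediated ketolisation of 6-oxo-2-oxo esters and the biosynthetic closure of 3-dehydroquinate). The dihydropyran closes by an endo [4+2] cycloaddition and the carbocycle by a 6-(enolendo)-exo-trig aldol addition. C-3 is set by the catalyst, whose ligand antipode is chosen to expose the Si face of the benzyloxy-bearing diene terminus; C-4 follows from suprafacial endo addition of the Z-alkene and is in any case the equatorial, thermodynamically preferred epimer next to the ketone; C-1 is set in a chair transition state with the ester equatorial and the activated ketone oxygen hydrogen-bonded to the axial benzyloxy oxygen, which places O-1 and O-3 cis, while the ketal centre at C-5 is transient. The step needs regioselective cycloaddition (the alkene carbon bearing silyloxy and methyl best carries positive charge and so bonds to the carbonyl oxygen, leaving the other carbon to bond to C-3), aldol closure faster than β-elimination of benzyl alcohol from 7 (six-membered intramolecular attack on a highly electrophilic 2-oxo ester, poor leaving group) and no dehydration of the tertiary ketol (dilute acid, ambient temperature).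

**Step 4**
Reactants: 8 methyl (1S,3R,4R)-3-(benzyloxy)-4-[(tert-butyldimethylsilyl)oxy]-1-hydroxy-5-oxocyclohexane-1-carboxylate
Product: 9 methyl (1R,3R,4S,5R)-3-(benzyloxy)-4-[(tert-butyldimethylsilyl)oxy]-1,5-dihydroxycyclohexane-1-carboxylate
Conditions: Me4NBH(OAc)3, MeCN/AcOH (1:1), −25 °C
Reagents that add atoms: none
Why: in this hydroxyl-directed (Evans–Saksena) reduction the acetoxyborohydride bound to the axial tertiary 1-OH delivers hydride to the same face of the C-5 ketone, so the new 5-OH should be equatorial, anti to O-1 and trans to the 4-silyloxy group.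

**Step 5**
Reactants: 9 methyl (1R,3R,4S,5R)-3-(benzyloxy)-4-[(tert-butyldimethylsilyl)oxy]-1,5-dihydroxycyclohexane-1-carboxylate
Product: 10 (1S,3R,4R,5R)-3-(benzyloxy)-4-[(tert-butyldimethylsilyl)oxy]-1-hydroxy-6-oxabicyclo[3.2.1]octan-7-one
Conditions: CSA (0.1 equiv), toluene, 70 °C, 4 Å MS
Reagents that add atoms: none
Why: acid-catalysed lactonisation (intramolecular transesterification) between the ester and the cis 5-OH closes the quinide γ-lactone, which protects O-5 and the carboxyl in one temporary ring without touching a stereocenter.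

**Step 6**
Reactants: 10 (1S,3R,4R,5R)-3-(benzyloxy)-4-[(tert-butyldimethylsilyl)oxy]-1-hydroxy-6-oxabicyclo[3.2.1]octan-7-one
Product: 11 (1S,3R,4R,5R)-4-[(tert-butyldimethylsilyl)oxy]-1,3-dihydroxy-6-oxabicyclo[3.2.1]octan-7-one
Conditions: H2 (1 atm), 10% Pd/C, EtOAc, rt
Reagents that add atoms: none
Why: catalytic hydrogenolysis of the benzyl ether frees O-3 while silyl ether and lactone persist, and no alkene is present yet.

**Step 7**
Reactants: 12 caffeic acid
Product: 13 (2E)-3-[3,4-bis(acetyloxy)phenyl]prop-2-enoic acid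
Conditions: Ac2O, pyridine, rt; then H2O
Reagents that add atoms: acetic anhydride, CC(=O)OC(C)=O
Why: O-acetylation masks both phenols for the acid chloride and acylation steps, any mixed anhydride at the carboxyl being hydrolysed on aqueous work-up.

**Step 8**
Reactants: 13 (2E)-3-[3,4-bis(acetyloxy)phenyl]prop-2-enoic acid
Product: 14 (2E)-3-[3,4-bis(acetyloxy)phenyl]prop-2-enoyl chloride
Conditions: (COCl)2, DMF (cat.), CH2Cl2, 0 °C → rt
Reagents that add atoms: oxalyl chloride, O=C(Cl)C(Cl)=O
Why: Vilsmeier-type activation converts the acid into the acid chloride without affecting the aryl acetates or the E-alkene.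

**Step 9**
Reactants: 11 (1S,3R,4R,5R)-4-[(tert-butyldimethylsilyl)oxy]-1,3-dihydroxy-6-oxabicyclo[3.2.1]octan-7-one; 14 (2E)-3-[3,4-bis(acetyloxy)phenyl]prop-2-enoyl chloride
Product: 15 (1R,3R,4R,5R)-4-[(tert-butyldimethylsilyl)oxy]-7-oxo-6-oxabicyclo[3.2.1]octane-1,3-diyl bis{(2E)-3-[3,4-bis(acetyloxy)phenyl]prop-2-enoate}
Conditions: 14 (3 equiv), DMAP (0.5 equiv), pyridine, CH2Cl2, 0 → 40 °C
Reagents that add atoms: none
Why: DMAP-catalysed acylation through the acylpyridinium ion esterifies the equatorial secondary 3-OH and, with excess reagent and gentle warming, the tertiary 1-OH, the only two free hydroxyls, without touching a stereocenter.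

**Step 10**
Reactants: 15 (1R,3R,4R,5R)-4-[(tert-butyldimethylsilyl)oxy]-7-oxo-6-oxabicyclo[3.2.1]octane-1,3-diyl bis{(2E)-3-[3,4-bis(acetyloxy)phenyl]prop-2-enoate}
Product: 16 (1R,3R,4S,5R)-1,3-bis{[(2E)-3-(3,4-dihydroxyphenyl)prop-2-enoyl]oxy}-4,5-dihydroxycyclohexane-1-carboxylic acid (1,3-dicaffeoylquinic acid)
Conditions: 2 M aq. HCl/THF (1:3), rt
Reagents that add atoms: water, O
Why: acid-catalysed hydrolysis should remove the four aryl acetates and the silyl ether and open the strained lactone, while the conjugated cinnamoyl esters are expected to persist and base-promoted acyl migration is avoided.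

**Compound list**
1 | benzyl vinyl ether | C=COCc1ccccc1 | starting material
2 | methyl chlorooxoacetate | COC(=O)C(=O)Cl | starting material
3 | methyl (3E)-4-(benzyloxy)-2-oxobut-3-enoate | COC(=O)C(=O)/C=C/OCc1ccccc1 | intermediate
4 | 1-[(tert-butyldimethylsilyl)oxy]propan-2-one | CC(=O)CO[Si](C)(C)C(C)(C)C | starting material
5 | tert-butyl(dimethyl){[(1Z)-2-[(trimethylsilyl)oxy]prop-1-en-1-yl]oxy}silane | C/C(O[Si](C)(C)C)=C/O[Si](C)(C)C(C)(C)C | intermediate
6 | methyl (2R,3R,4R)-4-(benzyloxy)-3-[(tert-butyldimethylsilyl)oxy]-2-methyl-2-[(trimethylsilyl)oxy]-3,4-dihydro-2H-pyran-6-carboxylate | COC(=O)C1=C[C@@H](OCc2ccccc2)[C@@H](O[Si](C)(C)C(C)(C)C)[C@@](C)(O[Si](C)(C)C)O1 | intermediate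
7 | methyl (4R,5R)-4-(benzyloxy)-5-[(tert-butyldimethylsilyl)oxy]-2,6-dioxoheptanoate | COC(=O)C(=O)C[C@@H](OCc1ccccc1)[C@@H](O[Si](C)(C)C(C)(C)C)C(C)=O | intermediate
8 | methyl (1S,3R,4R)-3-(benzyloxy)-4-[(tert-butyldimethylsilyl)oxy]-1-hydroxy-5-oxocyclohexane-1-carboxylate | COC(=O)[C@]1(O)C[C@@H](OCc2ccccc2)[C@@H](O[Si](C)(C)C(C)(C)C)C(=O)C1 | intermediate
9 | methyl (1R,3R,4S,5R)-3-(benzyloxy)-4-[(tert-butyldimethylsilyl)oxy]-1,5-dihydroxycyclohexane-1-carboxylate | COC(=O)[C@]1(O)C[C@@H](OCc2ccccc2)[C@@H](O[Si](C)(C)C(C)(C)C)[C@H](O)C1 | intermediate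
10 | (1S,3R,4R,5R)-3-(benzyloxy)-4-[(tert-butyldimethylsilyl)oxy]-1-hydroxy-6-oxabicyclo[3.2.1]octan-7-one | O=C1O[C@@H]2C[C@@]1(O)C[C@@H](OCc3ccccc3)[C@H]2O[Si](C)(C)C(C)(C)C | intermediate
11 | (1S,3R,4R,5R)-4-[(tert-butyldimethylsilyl)oxy]-1,3-dihydroxy-6-oxabicyclo[3.2.1]octan-7-one | O=C1O[C@@H]2C[C@@]1(O)C[C@@H](O)[C@H]2O[Si](C)(C)C(C)(C)C | intermediate
12 | caffeic acid | O=C(O)/C=C/c1ccc(O)c(O)c1 | starting material
13 | (2E)-3-[3,4-bis(acetyloxy)phenyl]prop-2-enoic acid | CC(=O)Oc1ccc(/C=C/C(=O)O)cc1OC(C)=O | intermediate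
14 | (2E)-3-[3,4-bis(acetyloxy)phenyl]prop-2-enoyl chloride | CC(=O)Oc1ccc(/C=C/C(=O)Cl)cc1OC(C)=O | intermediate
15 | (1R,3R,4R,5R)-4-[(tert-butyldimethylsilyl)oxy]-7-oxo-6-oxabicyclo[3.2.1]octane-1,3-diyl bis{(2E)-3-[3,4-bis(acetyloxy)phenyl]prop-2-enoate} | O=C1O[C@@H]2C[C@@]1(OC(=O)/C=C/c3ccc(OC(C)=O)c(OC(C)=O)c3)C[C@@H](OC(=O)/C=C/c3ccc(OC(C)=O)c(OC(C)=O)c3)[C@H]2O[Si](C)(C)C(C)(C)C | intermediate
16 | (1R,3R,4S,5R)-1,3-bis{[(2E)-3-(3,4-dihydroxyphenyl)prop-2-enoyl]oxy}-4,5-dihydroxycyclohexane-1-carboxylic acid | O=C(/C=C/c1ccc(O)c(O)c1)O[C@@H]1C[C@@](OC(=O)/C=C/c2ccc(O)c(O)c2)(C(=O)O)C[C@@H](O)[C@@H]1O | target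

Total step count: 10
Longest linear sequence: 7 steps (steps 1, 3, 4, 5, 6, 9, 10)

**Steps most likely to fail**

Step 3 (Proposed new method). The cascade may leak through loss of benzyl alcohol from the transient β-benzyloxy-2-oxo ester, through ring closure onto the wrong face of C-1, or through dehydration of the ketol. The fallback uses known reactions, makes the two bonds in separate operations and in the opposite order, sets out from 4 and returns at 11. Kinetic enolisation of 4 (LiN(iPr)2, Me3SiCl, THF, −78 °C) gives the terminal silyl enol ether tert-butyl(dimethyl)({2-[(trimethylsilyl)oxy]prop-2-en-1-yl}oxy)silane F1. Addition of commercial (1,3-dioxolan-2-ylmethyl)magnesium bromide to dimethyl oxalate at −78 °C gives methyl 3-(1,3-dioxolan-2-yl)-2-oxopropanoate F2. A Mukaiyama aldol addition of F1 to F2 under [Cu((S,S)-t-Bu-box)](OTf)2 catalysis forms C-6–C-1 and sets C-1, giving after mild acidic work-up methyl (2S)-5-[(tert-butyldimethylsilyl)oxy]-2-(1,3-dioxolan-2-ylmethyl)-2-hydroxy-4-oxopentanoate F3. Aqueous acid hydrolysis of the acetal gives methyl (2S)-5-[(tert-butyldimethylsilyl)oxy]-2-hydroxy-4-oxo-2-(2-oxoethyl)pentanoate F4. A proline-catalysed intramolecular aldol addition (6-enolendo) forms C-3–C-4 and should give methyl (1S,3R,4R)-4-[(tert-butyldimethylsilyl)oxy]-1,3-dihydroxy-5-oxocyclohexane-1-carboxylate F5, C-4 settling as the equatorial epimer. Hydroxyl-directed reduction as in step 4 gives methyl 4-O-(tert-butyldimethylsilyl)quinate F6, and lactonisation as in step 5 gives 11, so that steps 4 to 6 are bypassed.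

Step 9. The hindered tertiary 1-OH may acylate only slowly, so that mono-ester accumulates, and the basic medium may promote silyl migration from O-4 to O-3. The fallback sets out from 11 and returns at 16; it builds the caffeoyl groups on the oxygen atoms instead of transferring them. Alcoholysis of Meldrum's acid by 11 (toluene, 100 °C, a reaction that tolerates tertiary alcohols) gives the bis(hydrogen malonate) 3,3′-{[(1R,3R,4R,5R)-4-[(tert-butyldimethylsilyl)oxy]-7-oxo-6-oxabicyclo[3.2.1]octane-1,3-diyl]bis(oxy)}bis(3-oxopropanoic acid) F7. Knoevenagel–Doebner condensation with 3,4-dihydroxybenzaldehyde (pyridine, piperidine cat., 50 °C) gives (1R,3R,4R,5R)-4-[(tert-butyldimethylsilyl)oxy]-7-oxo-6-oxabicyclo[3.2.1]octane-1,3-diyl bis[(2E)-3-(3,4-dihydroxyphenyl)prop-2-enoate] F8. The aqueous acid treatment of step 10 then cleaves the silyl ether and opens the lactone to give 16.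

Step 5. Hot acid may shift or cleave the secondary silyl ether next to the free 5-OH, or the lactonisation may stop at equilibrium. The fallback sets out from 9 and returns at 10; it closes the ring by carboxyl activation instead of transesterification. Neutral ester cleavage with Me3SnOH (1,2-dichloroethane, 70 °C) gives (1R,3R,4S,5R)-3-(benzyloxy)-4-[(tert-butyldimethylsilyl)oxy]-1,5-dihydroxycyclohexane-1-carboxylic acid F9, which is closed at room temperature with 2-chloro-1-methylpyridinium iodide and Et3N in CH2Cl2 (Mukaiyama lactonisation) to give 10.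

**Further compounds**
F1 | step 3 | tert-butyl(dimethyl)({2-[(trimethylsilyl)oxy]prop-2-en-1-yl}oxy)silane | C=C(CO[Si](C)(C)C(C)(C)C)O[Si](C)(C)C
F2 | step 3 | methyl 3-(1,3-dioxolan-2-yl)-2-oxopropanoate | COC(=O)C(=O)CC1OCCO1
F3 | step 3 | methyl (2S)-5-[(tert-butyldimethylsilyl)oxy]-2-(1,3-dioxolan-2-ylmethyl)-2-hydroxy-4-oxopentanoate | COC(=O)[C@](O)(CC1OCCO1)CC(=O)CO[Si](C)(C)C(C)(C)C
F4 | step 3 | methyl (2S)-5-[(tert-butyldimethylsilyl)oxy]-2-hydroxy-4-oxo-2-(2-oxoethyl)pentanoate | COC(=O)[C@](O)(CC=O)CC(=O)CO[Si](C)(C)C(C)(C)C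
F5 | step 3 | methyl (1S,3R,4R)-4-[(tert-butyldimethylsilyl)oxy]-1,3-dihydroxy-5-oxocyclohexane-1-carboxylate | COC(=O)[C@]1(O)C[C@@H](O)[C@@H](O[Si](C)(C)C(C)(C)C)C(=O)C1
F6 | step 3 | methyl 4-O-(tert-butyldimethylsilyl)quinate | COC(=O)[C@]1(O)C[C@@H](O)[C@@H](O[Si](C)(C)C(C)(C)C)[C@H](O)C1
F7 | step 9 | 3,3′-{[(1R,3R,4R,5R)-4-[(tert-butyldimethylsilyl)oxy]-7-oxo-6-oxabicyclo[3.2.1]octane-1,3-diyl]bis(oxy)}bis(3-oxopropanoic acid) | O=C1O[C@@H]2C[C@@]1(OC(=O)CC(=O)O)C[C@@H](OC(=O)CC(=O)O)[C@H]2O[Si](C)(C)C(C)(C)C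
F8 | step 9 | (1R,3R,4R,5R)-4-[(tert-butyldimethylsilyl)oxy]-7-oxo-6-oxabicyclo[3.2.1]octane-1,3-diyl bis[(2E)-3-(3,4-dihydroxyphenyl)prop-2-enoate] | O=C1O[C@@H]2C[C@@]1(OC(=O)/C=C/c3ccc(O)c(O)c3)C[C@@H](OC(=O)/C=C/c3ccc(O)c(O)c3)[C@H]2O[Si](C)(C)C(C)(C)C
F9 | step 5 | (1R,3R,4S,5R)-3-(benzyloxy)-4-[(tert-butyldimethylsilyl)oxy]-1,5-dihydroxycyclohexane-1-carboxylic acid | OC(=O)[C@]1(O)C[C@@H](OCc2ccccc2)[C@@H](O[Si](C)(C)C(C)(C)C)[C@H](O)C1
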